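**Retrosynthetic overview**

1. Target 24 ⇐ 23 ⇐ 22: the end game is a desilylation after a 3‑OH‑directed 1,3‑syn reduction of the C5 ketone; the C9 ketone is carried unprotected.
2. 22 ⇐ 21 (key): the only ring, the 14‑membered lactone ring, is closed at C3–C4 by a BF3‑mediated Mukaiyama macro‑aldol of the C4=C5 (Z)‑enol silane onto the C3 aldehyde. Enabling feature: in the ring segment C1(=O)–C2H(CH3)–C3H(OH)–C4H(CH3)–C5, C3 is an aldol carbinol for a C5‑ketone donor, and C2 lies between the C1 lactone carbonyl and C3, so in the C3 aldehyde it is a freely epimerising 1,3‑dicarbonyl CH (both C2 epimers funnel into 2R while C3 and C4 are set).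
3. 21 ⇐ 18: a pseudo‑symmetric C4–C10 5,9‑diketone; both ethyl ketones (C9/C10 and C5/C4) come from the two carboxyl termini of desymmetrised meso‑2,4‑dimethylglutaric anhydride (C6, C8).
4. 18 ⇐ 4 + 12: C10–C11 by a boron aldol; aldehyde 12 (C11–C13, from an Evans syn aldol) already carries the O13–C1 ester of the C1–C3 unit 10, so O13 is never protected.
5. Ring order: all intermediates are acyclic up to 21; the 14‑membered ring forms in step 14 and no other ring is made.

Key step: step 14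

Remark: macrolide numbering is used for positions (C1 = lactone carbonyl, O13 on C13).
Assumption: (DHQD)2AQN‑catalysed methanolysis of 1 is taken to give hemiester 2 with the (2R,4S) configuration; if the sense is the opposite, the pseudoenantiomeric (DHQ)2AQN is used.
Remark: acid 10 is used as the (R)‑enantiomer only so that 11–20 are single diastereomers; its stereocentre (C2) is deliberately scrambled in 21 and reset in step 14.

**Route**

Step 1
Reactants: 1 meso‑2,4‑dimethylglutaric anhydride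
Product: 2 (2R,4S)‑5‑methoxy‑2,4‑dimethyl‑5‑oxopentanoic acid
Conditions: MeOH (10 equiv), (DHQD)2AQN (10 mol %), Et2O, −30 °C
Reagents that add atoms: methanol, CO
Why: Cinchona‑alkaloid‑catalysed desymmetrising alcoholysis of a meso anhydride, in which the quinuclidine base delivers methanol to one of the two enantiotopic carbonyls and so fixes C6 and C8 in one operation.

Step 2
Reactants: 2 (2R,4S)‑5‑methoxy‑2,4‑dimethyl‑5‑oxopentanoic acid
Product: 4 methyl (2S,4R)‑2,4‑dimethyl‑5‑oxoheptanoate, via acid chloride 3 (not isolated)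
Conditions: (COCl)2, DMF (cat.), CH2Cl2, 0 °C → rt; then Et2Zn (0.6 equiv), Pd(PPh3)4 (5 mol %), toluene, 0 °C → rt
Reagents that add atoms: diethylzinc, CC[Zn]CC; oxalyl chloride, O=C(Cl)C(=O)Cl (chlorine of 3 only)
Why: Negishi‑type acylation (Pd‑catalysed coupling of an acid chloride with a dialkylzinc) gives the C9 ethyl ketone under non‑basic conditions that leave the methyl ester and both α‑stereocentres untouched.

Step 3
Reactants: 5 (S)‑4‑benzyl‑3‑propanoyloxazolidin‑2‑one; 6 acetaldehyde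
Product: 8 (S)‑4‑benzyl‑3‑[(2S,3R)‑3‑hydroxy‑2‑methylbutanoyl]oxazolidin‑2‑one, via boron enolate 7 (not isolated)
Conditions: Bu2BOTf, iPr2NEt, CH2Cl2, −78 → 0 °C; MeCHO, −78 → 0 °C; pH 7 buffer, MeOH, 30% H2O2, 0 °C
Reagents that add atoms: dibutylboron triflate, CCCCB(CCCC)OS(=O)(=O)C(F)(F)F (boron of 7 only)
Why: Evans syn aldol, in which the (Z)‑boron enolate reacts through a Zimmerman–Traxler chair on the face left open by the benzyl group of the auxiliary and so sets C12 and C13 as the (2S,3R) syn pair.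

Step 4
Reactants: 8 (S)‑4‑benzyl‑3‑[(2S,3R)‑3‑hydroxy‑2‑methylbutanoyl]oxazolidin‑2‑one
Product: 9 S‑ethyl (2S,3R)‑3‑hydroxy‑2‑methylbutanethioate
Conditions: EtSH, n‑BuLi, THF, −78 → 0 °C; aq. NH4Cl
Reagents that add atoms: ethanethiol, CCS
Why: Transthioesterification, in which lithium ethanethiolate attacks the exocyclic imide carbonyl and releases the auxiliary, giving a thioester that can later be reduced to the aldehyde in the presence of an ester.

Step 5
Reactants: 9 S‑ethyl (2S,3R)‑3‑hydroxy‑2‑methylbutanethioate; 10 (R)‑3‑(benzyloxy)‑2‑methylpropanoic acid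
Product: 11 S‑ethyl (2S,3R)‑3‑{[(2R)‑3‑(benzyloxy)‑2‑methylpropanoyl]oxy}‑2‑methylbutanethioate
Conditions: DCC, DMAP (0.2 equiv), CH2Cl2, 0 °C → rt
Reagents that add atoms: none
Why: Steglich esterification makes the O13–C1 ester bond at the outset, so that O13 needs no protecting group and the later C9 ketone never meets a free 13‑OH (no 9,13‑hemiketal), and no stereocentre is created.

Step 6
Reactants: 11 S‑ethyl (2S,3R)‑3‑{[(2R)‑3‑(benzyloxy)‑2‑methylpropanoyl]oxy}‑2‑methylbutanethioate
Product: 12 (2R,3S)‑3‑methyl‑4‑oxobutan‑2‑yl (2R)‑3‑(benzyloxy)‑2‑methylpropanoate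
Conditions: Et3SiH, Pd/C (10 wt % palladium on carbon), acetone, rt
Reagents that add atoms: none
Why: Fukuyama reduction of the thioester gives the C11 aldehyde under neutral conditions that spare the ester, the benzyl ether and the α‑stereocentre.

Step 7
Reactants: 4 methyl (2S,4R)‑2,4‑dimethyl‑5‑oxoheptanoate; 12 (2R,3S)‑3‑methyl‑4‑oxobutan‑2‑yl (2R)‑3‑(benzyloxy)‑2‑methylpropanoate
Product: 14 methyl (2S,4R,6R,7S,8R,9R)‑9‑{[(2R)‑3‑(benzyloxy)‑2‑methylpropanoyl]oxy}‑7‑hydroxy‑2,4,6,8‑tetramethyl‑5‑oxodecanoate, via boron enolate 13 (not isolated)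
Conditions: 4 (1.2 equiv), Bu2BOTf, iPr2NEt, CH2Cl2, −78 → 0 °C; 12, −78 → −20 °C; pH 7 buffer, MeOH, 30% H2O2, 0 °C
Reagents that add atoms: dibutylboron triflate, CCCCB(CCCC)OS(=O)(=O)C(F)(F)F (boron of 13 only)
Why: Boron aldol, in which the (Z)‑enolate 13 adds through a chair transition state (10,11‑syn) and, as (Z)‑enolates do with α‑methyl aldehydes to avoid a syn‑pentane interaction, on the anti‑Felkin face (11,12‑anti), which sets C10 and C11 while the C8 centre of the ketone exerts only a weak bias.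

Step 8
Reactants: 14 aldol adduct (C5 methyl ester, 9‑ketone, 11‑OH, O13 ester)
Product: 15 11‑O‑tert‑butyldimethylsilyl ether of 14
Conditions: TBSOTf, 2,6‑lutidine, CH2Cl2, −78 °C
Reagents that add atoms: tert‑butyldimethylsilyl triflate, CC(C)(C)[Si](C)(C)OS(=O)(=O)C(F)(F)F
Why: Silylation of the β‑hydroxy ketone with a silyl triflate and a hindered base is too mild for retro‑aldol or β‑elimination and installs the one protecting group that stays to the end.

Step 9
Reactants: 15 11‑O‑TBS ether of 14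
Product: 16 carboxylic acid from 15 (C5 CO2H)
Conditions: Me3SnOH, ClCH2CH2Cl, 80 °C; 5% aq. HCl wash
Reagents that add atoms: trimethyltin hydroxide, C[Sn](C)(C)O (oxygen of the CO2H group)
Why: Tin‑hydroxide ester cleavage is selective for the methyl ester over the secondary, α‑branched C13 ester and is near‑neutral, so the silyl ether and the epimerisable centres C6, C8 and C10 are kept.

Step 10
Reactants: 16 carboxylic acid (C5 CO2H)
Product: 18 5,9‑diketone (C5 ethyl ketone; C4 and its methyl now in place), via acid chloride 17 (not isolated)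
Conditions: 1‑chloro‑N,N,2‑trimethylprop‑1‑en‑1‑amine, CH2Cl2, 0 °C → rt; then Et2Zn (0.6 equiv), Pd(PPh3)4 (5 mol %), toluene, 0 °C → rt
Reagents that add atoms: diethylzinc, CC[Zn]CC; 1‑chloro‑N,N,2‑trimethylprop‑1‑en‑1‑amine, CC(C)=C(Cl)N(C)C (chlorine of 17 only)
Why: The same Negishi‑type acylation as in step 2, with the acid chloride made under neutral conditions, installs the second ethyl ketone without addition of the zinc reagent to the hindered C9 ketone.

Step 11
Reactants: 18 5,9‑diketone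
Product: 19 (Z)‑C4=C5 tert‑butyldimethylsilyl enol ether of 18
Conditions: TBSOTf (1.3 equiv), Et3N, CH2Cl2, −78 → −30 °C
Reagents that add atoms: tert‑butyldimethylsilyl triflate, CC(C)(C)[Si](C)(C)OS(=O)(=O)C(F)(F)F
Why: Soft enolisation with a silyl triflate and a tertiary amine silylates only the ketone that has an α‑CH2 (C5; the C9 ketone has two α‑methines) and gives the (Z)‑enol silane, the isomer free of A(1,3) strain between the C4 methyl and the C6 branch.

Step 12
Reactants: 19 (Z)‑enol silane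
Product: 20 primary alcohol from 19 (C3 OH)
Conditions: H2 (1 atm), Pd/C (10 wt % palladium on carbon), EtOAc, rt
Reagents that add atoms: none
Why: Hydrogenolysis removes the primary benzyl ether, and the trisubstituted enol silane, the ketone and the silyl ether are expected to survive a short exposure in a neutral aprotic solvent.

Step 13
Reactants: 20 primary alcohol
Product: 21 α‑formyl ester (C3 aldehyde; both C2 epimers and the enol in equilibrium)
Conditions: Dess–Martin periodinane, pyridine, CH2Cl2, 0 °C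
Reagents that add atoms: none
Why: Dess–Martin oxidation under pyridine buffering gives the aldehyde without acid that would hydrolyse the enol silane, and C2 now lies between two carbonyls and equilibrates, so the configuration brought in with 10 no longer matters.

Step 14
Reactants: 21 α‑formyl ester
Product: 22 macrocyclic aldol (14‑membered lactone; 3‑OH, 5‑ketone, 9‑ketone, 11‑OTBS)
Conditions: BF3·OEt2 (3 equiv, added over 6 h), CH2Cl2 (1 mM in 21), −40 → −20 °C; sat. aq. NaHCO3
Reagents that add atoms: none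
Why: Proposed new method: BF3 binds the C3 aldehyde of the α‑formyl ester as a monodentate Lewis acid (no chelate to the C1 ester) and C4 of the (Z)‑enol silane attacks it through an open, antiperiplanar Mukaiyama transition state, the silyl group leaving as its fluoride; the closest known reaction type is the intermolecular BF3·OEt2 Mukaiyama aldol of (Z)‑enol silanes of ethyl ketones with α‑methyl aldehydes, which delivers the Felkin syn,syn stereotriad, and the new elements are its use as a macrocyclisation and the racemising α‑formyl ester as acceptor. The 14‑membered ring closes in the 14‑(enolendo)‑exo‑trig mode. C2 is a 1,3‑dicarbonyl CH that should epimerise through the enol faster than the ring closes when BF3·OEt2 is fed slowly at 1 mM, so both C2 epimers of 21 drain (Curtin–Hammett) through the polar Felkin–Anh/Cornforth arrangement in which the C1 ester opposes the aldehyde dipole and the nucleophile passes the C2 hydrogen, which gives 2,3‑syn. C3 and C4 arise together as the 3,4‑syn pair expected for a (Z)‑enol silane with a branched substituent (C6) on the enol carbon, and the C4 face is chosen by the C6 stereocentre, whose hydrogen eclipses the enol double bond so that the aldehyde enters past the C6 methyl and anti to C7 (4,6‑anti). The step needs the aldehyde to react in preference to the C9 ketone, which is secured because BF3 activates only the aldehyde and the α,α′‑dibranched C9 ketone would have to form a quaternary carbinol in a six‑membered aldol, and it needs ring closure to beat oligomerisation, which the high dilution secures. The face selectivity of the enol silane is the least secured element and is dealt with under the risks.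

Step 15
Reactants: 22 macrocyclic aldol
Product: 23 11‑O‑tert‑butyldimethylsilyl‑8,8a‑deoxyoleandolide
Conditions: Et2BOMe, THF/MeOH (4:1), −78 °C; NaBH4, −78 °C; AcOH, then MeOH co‑evaporation
Reagents that add atoms: none
Why: Narasaka–Prasad reduction, in which 3‑OH and the C5 ketone form a six‑membered boron chelate that is activated towards borohydride and takes hydride axially to give the 3,5‑syn diol (5S), while the unchelated, α,α′‑dibranched C9 ketone is not expected to react at −78 °C.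

Step 16
Reactants: 23 11‑O‑TBS‑8,8a‑deoxyoleandolide
Product: 24 8,8a‑deoxyoleandolide
Conditions: 48% aq. HF, MeCN, 0 °C → rt
Reagents that add atoms: none
Why: Fluoride‑mediated desilylation frees 11‑OH under mildly acidic conditions that should neither epimerise C8/C10 nor open the lactone, giving the target (which may sit in equilibrium with its 5,9‑hemiketal).

**Compound list**

1 | meso‑2,4‑dimethylglutaric anhydride [(3R,5S)‑3,5‑dimethyloxane‑2,6‑dione] | O=C1[C@@H](C)C[C@@H](C)C(=O)O1 | starting material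
2 | (2R,4S)‑5‑methoxy‑2,4‑dimethyl‑5‑oxopentanoic acid | COC(=O)[C@@H](C)C[C@@H](C)C(=O)O | intermediate
3 | methyl (2S,4R)‑5‑chloro‑2,4‑dimethyl‑5‑oxopentanoate (acid chloride of 2) | COC(=O)[C@@H](C)C[C@@H](C)C(=O)Cl | intermediate
4 | methyl (2S,4R)‑2,4‑dimethyl‑5‑oxoheptanoate (C5 ester, C9 ethyl ketone) | COC(=O)[C@@H](C)C[C@@H](C)C(=O)CC | intermediate
5 | (S)‑4‑benzyl‑3‑propanoyloxazolidin‑2‑one | CCC(=O)N1[C@@H](Cc2ccccc2)COC1=O | starting material
6 | acetaldehyde | CC=O | starting material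
7 | (Z)‑dibutylboron enolate of 5 | CCCCB(CCCC)O/C(=C\C)N1[C@@H](Cc2ccccc2)COC1=O | intermediate
8 | (S)‑4‑benzyl‑3‑[(2S,3R)‑3‑hydroxy‑2‑methylbutanoyl]oxazolidin‑2‑one | O=C1OC[C@H](Cc2ccccc2)N1C(=O)[C@@H](C)[C@@H](C)O | intermediate
9 | S‑ethyl (2S,3R)‑3‑hydroxy‑2‑methylbutanethioate | CCSC(=O)[C@@H](C)[C@@H](C)O | intermediate
10 | (R)‑3‑(benzyloxy)‑2‑methylpropanoic acid (commercial; the O‑benzyl acid of methyl (R)‑3‑hydroxy‑2‑methylpropanoate) | OC(=O)[C@H](C)COCc1ccccc1 | starting material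
11 | S‑ethyl (2S,3R)‑3‑{[(2R)‑3‑(benzyloxy)‑2‑methylpropanoyl]oxy}‑2‑methylbutanethioate | CCSC(=O)[C@@H](C)[C@@H](C)OC(=O)[C@H](C)COCc1ccccc1 | intermediate
12 | (2R,3S)‑3‑methyl‑4‑oxobutan‑2‑yl (2R)‑3‑(benzyloxy)‑2‑methylpropanoate (C11 aldehyde with C12, C13 and the C1–C3 ester) | O=C[C@@H](C)[C@@H](C)OC(=O)[C@H](C)COCc1ccccc1 | intermediate
13 | (Z)‑dibutylboron enolate of 4 (C9=C10) | C/C=C(\OB(CCCC)CCCC)[C@H](C)C[C@H](C)C(=O)OC | intermediate
14 | methyl (2S,4R,6R,7S,8R,9R)‑9‑{[(2R)‑3‑(benzyloxy)‑2‑methylpropanoyl]oxy}‑7‑hydroxy‑2,4,6,8‑tetramethyl‑5‑oxodecanoate | COC(=O)[C@@H](C)C[C@@H](C)C(=O)[C@H](C)[C@@H](O)[C@@H](C)[C@@H](C)OC(=O)[C@H](C)COCc1ccccc1 | intermediate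
15 | 11‑O‑TBS ether of 14 | COC(=O)[C@@H](C)C[C@@H](C)C(=O)[C@H](C)[C@@H](O[Si](C)(C)C(C)(C)C)[C@@H](C)[C@@H](C)OC(=O)[C@H](C)COCc1ccccc1 | intermediate
16 | carboxylic acid from 15 (C5 CO2H) | OC(=O)[C@@H](C)C[C@@H](C)C(=O)[C@H](C)[C@@H](O[Si](C)(C)C(C)(C)C)[C@@H](C)[C@@H](C)OC(=O)[C@H](C)COCc1ccccc1 | intermediate
17 | acid chloride of 16 | ClC(=O)[C@@H](C)C[C@@H](C)C(=O)[C@H](C)[C@@H](O[Si](C)(C)C(C)(C)C)[C@@H](C)[C@@H](C)OC(=O)[C@H](C)COCc1ccccc1 | intermediate
18 | 5,9‑diketone (C5 ethyl ketone, C9 ketone, 11‑OTBS, O13 ester of 10; stereocentres C6, C8, C10–C13 as in the target) | CCC(=O)[C@@H](C)C[C@@H](C)C(=O)[C@H](C)[C@@H](O[Si](C)(C)C(C)(C)C)[C@@H](C)[C@@H](C)OC(=O)[C@H](C)COCc1ccccc1 | intermediate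
19 | (Z)‑C4=C5 tert‑butyldimethylsilyl enol ether of 18 | C/C=C(\O[Si](C)(C)C(C)(C)C)[C@@H](C)C[C@@H](C)C(=O)[C@H](C)[C@@H](O[Si](C)(C)C(C)(C)C)[C@@H](C)[C@@H](C)OC(=O)[C@H](C)COCc1ccccc1 | intermediate
20 | primary alcohol from 19 (C3 OH; benzyl removed) | C/C=C(\O[Si](C)(C)C(C)(C)C)[C@@H](C)C[C@@H](C)C(=O)[C@H](C)[C@@H](O[Si](C)(C)C(C)(C)C)[C@@H](C)[C@@H](C)OC(=O)[C@H](C)CO | intermediate
21 | α‑formyl ester from 20 (C3 aldehyde; C2 unassigned: both epimers and the enol) | C/C=C(\O[Si](C)(C)C(C)(C)C)[C@@H](C)C[C@@H](C)C(=O)[C@H](C)[C@@H](O[Si](C)(C)C(C)(C)C)[C@@H](C)[C@@H](C)OC(=O)C(C)C=O | intermediate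
22 | 5‑oxo‑11‑O‑TBS macrolide (14‑membered lactone; 3‑OH, 5‑ and 9‑ketones; C2, C3, C4, C6, C8, C10–C13 as in the target) | C[C@@H]1C(=O)[C@@H](C)C[C@@H](C)C(=O)[C@H](C)[C@@H](O[Si](C)(C)C(C)(C)C)[C@@H](C)[C@@H](C)OC(=O)[C@H](C)[C@H]1O | intermediate
23 | 11‑O‑tert‑butyldimethylsilyl‑8,8a‑deoxyoleandolide | C[C@@H]1[C@@H](O)[C@@H](C)C[C@@H](C)C(=O)[C@H](C)[C@@H](O[Si](C)(C)C(C)(C)C)[C@@H](C)[C@@H](C)OC(=O)[C@H](C)[C@H]1O | intermediate
24 | 8,8a‑deoxyoleandolide | C[C@@H]1[C@@H](O)[C@@H](C)C[C@@H](C)C(=O)[C@H](C)[C@@H](O)[C@@H](C)[C@@H](C)OC(=O)[C@H](C)[C@H]1O | target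

**Step count and risks**

Total steps: 16. Longest linear sequence: 14 steps (5 → 8 → 9 → 11 → 12 → 14 → 15 → 16 → 18 → 19 → 20 → 21 → 22 → 23 → 24; steps 3–16).

Steps most likely to fail:

1. Step 14 (proposed new method). What may go wrong:
   - the enol silane may attack with the wrong π‑face, or through an anti‑aldol geometry, in the macrocyclic transition state;
   - C2 may epimerise more slowly than the ring closes, so that half of the material reacts mismatched;
   - the acidic enol tautomer may protodesilylate the enol silane, or oligomers may form.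

   Fallback (known chemistry only; sets out from 9 and 4, comes back at 23): the C3–C4 bond is made intermolecularly and the ring is closed at O13–C1 by macrolactonisation. Thioester 9 is O‑benzylated (benzyl trichloroacetimidate, TfOH cat.) to S‑ethyl (2S,3R)‑3‑(benzyloxy)‑2‑methylbutanethioate F1, and Fukuyama reduction gives (2S,3R)‑3‑(benzyloxy)‑2‑methylbutanal F2. The boron aldol of 4 (through 13) with F2 gives the 13‑O‑benzyl adduct F3, and silylation gives its 11‑O‑TBS ether F4. Me3SnOH gives acid F5, the α‑chloroenamine gives acid chloride F6 (not isolated), and Et2Zn/Pd(PPh3)4 gives diketone F7; TBSOTf/Et3N then gives (Z)‑enol silane F8. The known intermolecular BF3·OEt2 Mukaiyama aldol of F8 with (S)‑3‑(benzyloxy)‑2‑methylpropanal F9 (Swern oxidation of commercial (R)‑3‑(benzyloxy)‑2‑methylpropan‑1‑ol) should give the Felkin syn,syn adduct F10. Narasaka–Prasad reduction gives the 3,5‑syn diol F11, and 2,2‑dimethoxypropane/PPTS gives acetonide F12. Hydrogenolysis of both benzyl ethers gives the 1,13‑diol F13, and TEMPO/PhI(OAc)2 in aqueous MeCN oxidises the primary alcohol to the seco‑acid F14. Yamaguchi macrolactonisation through the mixed anhydride F15 (not isolated; 2,4,6‑trichlorobenzoyl chloride, Et3N, then DMAP, toluene, high dilution) closes the ring to the 3,5‑acetonide F16, and PPTS in MeOH removes the acetonide to return to 23.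

2. Step 7. What may go wrong: the anti‑Felkin/syn preference may erode in the double stereodifferentiation with the α′‑stereocentre of 4, and the β‑acyloxy aldehyde 12 may undergo β‑elimination to the enal before it is captured.

   Fallback (sets out from 9 and 4, comes back at 15): the order of esterification and aldol is reversed, so that the aldol runs on the robust β‑benzyloxy aldehyde, the substrate class for which anti‑Felkin additions of (Z)‑boron enolates are best documented, and which also allows a chiral diisopinocampheylboron enolate to be used as reagent control. 9 is taken through F1 and F2 as above, and the aldol with 4 and silylation give F3 and F4. Hydrogenolysis (H2, Pd/C, EtOAc) gives the 13‑hydroxy ketone F17, which is in equilibrium with its 9,13‑hemiketal; Steglich esterification with 10 (DCC, DMAP) drains the open form and returns to 15.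

3. Step 12. What may go wrong: the enol silane may be partly hydrogenated, or hydrolysed by adventitious acid on the catalyst, during the debenzylation.

   Fallback (sets out from 18, comes back at 21): the alcohol is unveiled and oxidised first and the silyl group is put on last. Hydrogenolysis of 18 gives the primary alcohol F18, and Dess–Martin oxidation gives the α‑formyl ester diketone F19. TBSOTf (2.5 equiv)/Et3N silylates both the C5 ethyl ketone and the enol of the formyl ester to give the bis‑silyl compound F20. Its vinylogous silyl ester is far more labile than the ketone enol silane and is cleaved selectively (MeOH, pH 7 buffer, 0 °C) to return to 21.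

**Further compounds**

F1 | step 14 | S‑ethyl (2S,3R)‑3‑(benzyloxy)‑2‑methylbutanethioate | CCSC(=O)[C@@H](C)[C@@H](C)OCc1ccccc1
F2 | step 14 | (2S,3R)‑3‑(benzyloxy)‑2‑methylbutanal | O=C[C@@H](C)[C@@H](C)OCc1ccccc1
F3 | step 14 | 13‑O‑benzyl aldol adduct (C5 methyl ester, 9‑ketone, 11‑OH) | COC(=O)[C@@H](C)C[C@@H](C)C(=O)[C@H](C)[C@@H](O)[C@@H](C)[C@@H](C)OCc1ccccc1
F4 | step 14 | 11‑O‑TBS ether of F3 | COC(=O)[C@@H](C)C[C@@H](C)C(=O)[C@H](C)[C@@H](O[Si](C)(C)C(C)(C)C)[C@@H](C)[C@@H](C)OCc1ccccc1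
F5 | step 14 | carboxylic acid from F4 (C5 CO2H) | OC(=O)[C@@H](C)C[C@@H](C)C(=O)[C@H](C)[C@@H](O[Si](C)(C)C(C)(C)C)[C@@H](C)[C@@H](C)OCc1ccccc1
F6 | step 14 | acid chloride of F5 | ClC(=O)[C@@H](C)C[C@@H](C)C(=O)[C@H](C)[C@@H](O[Si](C)(C)C(C)(C)C)[C@@H](C)[C@@H](C)OCc1ccccc1
F7 | step 14 | 13‑O‑benzyl 5,9‑diketone | CCC(=O)[C@@H](C)C[C@@H](C)C(=O)[C@H](C)[C@@H](O[Si](C)(C)C(C)(C)C)[C@@H](C)[C@@H](C)OCc1ccccc1
F8 | step 14 | (Z)‑C4=C5 TBS enol ether of F7 | C/C=C(\O[Si](C)(C)C(C)(C)C)[C@@H](C)C[C@@H](C)C(=O)[C@H](C)[C@@H](O[Si](C)(C)C(C)(C)C)[C@@H](C)[C@@H](C)OCc1ccccc1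
F9 | step 14 | (S)‑3‑(benzyloxy)‑2‑methylpropanal | O=C[C@@H](C)COCc1ccccc1
F10 | step 14 | open‑chain aldol adduct (C1 CH2OBn, 3‑OH, 5‑ketone, 9‑ketone, 11‑OTBS, 13‑OBn) | c1ccccc1COC[C@H](C)[C@@H](O)[C@H](C)C(=O)[C@@H](C)C[C@@H](C)C(=O)[C@H](C)[C@@H](O[Si](C)(C)C(C)(C)C)[C@@H](C)[C@@H](C)OCc1ccccc1
F11 | step 14 | 3,5‑syn diol from F10 | c1ccccc1COC[C@H](C)[C@@H](O)[C@H](C)[C@@H](O)[C@@H](C)C[C@@H](C)C(=O)[C@H](C)[C@@H](O[Si](C)(C)C(C)(C)C)[C@@H](C)[C@@H](C)OCc1ccccc1
F12 | step 14 | 3,5‑acetonide of F11 | c1ccccc1COC[C@H](C)[C@@H]2[C@H](C)[C@@H](OC(C)(C)O2)[C@@H](C)C[C@@H](C)C(=O)[C@H](C)[C@@H](O[Si](C)(C)C(C)(C)C)[C@@H](C)[C@@H](C)OCc1ccccc1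
F13 | step 14 | 1,13‑diol from F12 | OC[C@H](C)[C@@H]1[C@H](C)[C@@H](OC(C)(C)O1)[C@@H](C)C[C@@H](C)C(=O)[C@H](C)[C@@H](O[Si](C)(C)C(C)(C)C)[C@@H](C)[C@@H](C)O
F14 | step 14 | seco‑acid (C1 CO2H, 13‑OH, 3,5‑acetonide, 11‑OTBS) | OC(=O)[C@H](C)[C@@H]1[C@H](C)[C@@H](OC(C)(C)O1)[C@@H](C)C[C@@H](C)C(=O)[C@H](C)[C@@H](O[Si](C)(C)C(C)(C)C)[C@@H](C)[C@@H](C)O
F15 | step 14 | mixed 2,4,6‑trichlorobenzoic anhydride of F14 | O=C(OC(=O)c1c(Cl)cc(Cl)cc1Cl)[C@H](C)[C@@H]2[C@H](C)[C@@H](OC(C)(C)O2)[C@@H](C)C[C@@H](C)C(=O)[C@H](C)[C@@H](O[Si](C)(C)C(C)(C)C)[C@@H](C)[C@@H](C)O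
F16 | step 14 | 3,5‑O‑isopropylidene‑11‑O‑TBS‑8,8a‑deoxyoleandolide | C[C@@H]1[C@@H](OC(C)(C)O2)[C@@H](C)C[C@@H](C)C(=O)[C@H](C)[C@@H](O[Si](C)(C)C(C)(C)C)[C@@H](C)[C@@H](C)OC(=O)[C@H](C)[C@H]12
F17 | step 7 | 13‑hydroxy ketone from F4 (C5 methyl ester, 9‑ketone, 11‑OTBS, 13‑OH; open form) | COC(=O)[C@@H](C)C[C@@H](C)C(=O)[C@H](C)[C@@H](O[Si](C)(C)C(C)(C)C)[C@@H](C)[C@@H](C)O
F18 | step 12 | primary alcohol from 18 (5,9‑diketone, C3 OH) | CCC(=O)[C@@H](C)C[C@@H](C)C(=O)[C@H](C)[C@@H](O[Si](C)(C)C(C)(C)C)[C@@H](C)[C@@H](C)OC(=O)[C@H](C)CO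
F19 | step 12 | α‑formyl ester 5,9‑diketone (C2 unassigned) | CCC(=O)[C@@H](C)C[C@@H](C)C(=O)[C@H](C)[C@@H](O[Si](C)(C)C(C)(C)C)[C@@H](C)[C@@H](C)OC(=O)C(C)C=O
F20 | step 12 | bis‑silyl compound (C4=C5 enol silane and O‑silylated enol of the formyl ester) | C/C=C(\O[Si](C)(C)C(C)(C)C)[C@@H](C)C[C@@H](C)C(=O)[C@H](C)[C@@H](O[Si](C)(C)C(C)(C)C)[C@@H](C)[C@@H](C)OC(=O)C(C)=CO[Si](C)(C)C(C)(C)C
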